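**Retrosynthetic overview**

1. Numbering: ring B is the dihydronaphthalene ring C1(aryl)–C2–C3=C4–C4a–C8a, ring A the fused catechol ring, ring C the catechol ring on C1. Rabdosiin comes from one acidolysis of its tetra-acetonide bis(tert-butyl ester).
2. Ring B is closed last, in a [3+3] palladium domino: C4–C4a by Heck arylation and C1–C2 by intramolecular benzylic alkylation. The partners are an ortho-iodo benzhydryl carbonate (rings A and C with C1) and an itaconate diester (C2–C3–C4 with both depside arms already attached).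
3. Enabling feature: C1 is doubly benzylic (between ring A and ring C, each with an oxygen para to it), so a C1–O bond ionises on palladium. C2–H is α to its ester and vinylogous through C3=C4 to ring A, so it is acidic. C4 is the free CH2 end of an itaconate, and C4a/C8a are ortho neighbours on ring A.
4. The benzhydryl carbonate comes from an enantioselective aryl transfer to an ortho-iodo aldehyde. The itaconate comes from a double Mitsunobu esterification (inversion) of itaconic acid with an (S)-aryl-lactate made by glycidate opening.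
5. All four catechol rings come from one aryl bromide; no ring other than ring B is built.

Key step: step 9

Assumption: the target SMILES is read as (1R,2S)-trans in ring B with both depside (lactate) carbons R.
Assumption: 5-bromo-2,2-dimethyl-1,3-benzodioxole and (+)-MIB ((+)-3-exo-morpholinoisoborneol) are taken as purchasable.

**Route**

Step 1
Reactants: 1 5-bromo-2,2-dimethyl-1,3-benzodioxole
Product: 2 2,2-dimethyl-1,3-benzodioxole-5-carbaldehyde
Conditions: Pd(OAc)2 (0.5 mol %), di(1-adamantyl)-n-butylphosphine (1.5 mol %), TMEDA (1.1 equiv), CO/H2 (1:1, 5 bar), toluene, 100 °C; 1 M NaOH wash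
Reagents that add atoms: carbon monoxide, [C-]#[O+]
Why: Palladium-catalysed reductive carbonylation (formylation) of an aryl bromide, in which oxidative addition, CO insertion to the aroylpalladium bromide and amine-assisted hydrogenolysis by H2 give the aldehyde, a sequence that tolerates electron-rich bromoarenes and, being free of acid, the ketal; no stereocentre is involved.

Step 2
Reactants: 2 2,2-dimethyl-1,3-benzodioxole-5-carbaldehyde
Product: 3 6-iodo-2,2-dimethyl-1,3-benzodioxole-5-carbaldehyde
Conditions: I2, AgOCOCF3, CH2Cl2, 0 °C → rt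
Reagents that add atoms: iodine, II
Why: Silver-assisted electrophilic aromatic iodination should go para to a ring oxygen and ortho to the formyl group (position 6), as in the halogenation of piperonal-type aldehydes, and the anhydrous medium should spare the ketal.

Step 3
Reactants: 1 5-bromo-2,2-dimethyl-1,3-benzodioxole, 3 6-iodo-2,2-dimethyl-1,3-benzodioxole-5-carbaldehyde
Product: 6 (R)-(6-iodo-2,2-dimethyl-1,3-benzodioxol-5-yl)(2,2-dimethyl-1,3-benzodioxol-5-yl)methanol, via aryllithium 4 (not isolated), via arylbutylzinc 5 (not isolated)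
Conditions: 1, n-BuLi, t-BuOMe, −78 °C; ZnCl2; n-BuLi; TEEDA; (+)-MIB (5 mol %), 3, 0 °C; aq. NH4Cl
Reagents that add atoms: none
Why: Amino-alcohol-catalysed enantioselective aryl transfer from a mixed aryl(butyl)zinc to an aldehyde (aryl migrates in preference to butyl, TEEDA ties up LiCl to suppress the racemic background, the organozinc leaves the aryl iodide alone); by analogy with dialkylzinc additions, where the (−)-ligand delivers the carbon group to the Si face of aryl aldehydes, the (+)-ligand should deliver ring C to the Re face of 3 and set the (R)-carbinol.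

Step 4
Reactants: 6 (R)-(6-iodo-2,2-dimethyl-1,3-benzodioxol-5-yl)(2,2-dimethyl-1,3-benzodioxol-5-yl)methanol
Product: 7 tert-butyl (R)-(6-iodo-2,2-dimethyl-1,3-benzodioxol-5-yl)(2,2-dimethyl-1,3-benzodioxol-5-yl)methyl carbonate
Conditions: Boc2O, DMAP (10 mol %), CH2Cl2, 0 °C
Reagents that add atoms: di-tert-butyl dicarbonate, CC(C)(C)OC(=O)OC(=O)OC(C)(C)C
Why: DMAP-catalysed O-acylation of the secondary alcohol breaks no bond at the stereocentre, so the (R) configuration is carried over.

Step 5
Reactants: 1 5-bromo-2,2-dimethyl-1,3-benzodioxole, 8 methyl (S)-oxirane-2-carboxylate (methyl (S)-glycidate)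
Product: 10 methyl (2S)-3-(2,2-dimethyl-1,3-benzodioxol-5-yl)-2-hydroxypropanoate, via arylmagnesium bromide 9 (not isolated)
Conditions: Mg, THF, 40 °C; CuI (10 mol %), 8, THF, −40 → −20 °C; aq. NH4Cl
Reagents that add atoms: none
Why: Copper-catalysed SN2 opening of the epoxide by the aryl Grignard reagent at the unsubstituted CH2 is faster than ester addition at low temperature; the stereocentre is not touched, so (S) is retained.

Step 6
Reactants: 10 methyl (2S)-3-(2,2-dimethyl-1,3-benzodioxol-5-yl)-2-hydroxypropanoate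
Product: 11 (2S)-3-(2,2-dimethyl-1,3-benzodioxol-5-yl)-2-hydroxypropanoic acid
Conditions: LiOH, THF/H2O, 0 °C; 1 M HCl to pH 3, 0 °C
Reagents that add atoms: lithium hydroxide, [Li+].[OH-]
Why: Ester saponification by acyl–oxygen cleavage; an α-hydroxy carboxylate does not racemise under these conditions, and the ketal is stable to base and to a brief cold acidification.

Step 7
Reactants: 11 (2S)-3-(2,2-dimethyl-1,3-benzodioxol-5-yl)-2-hydroxypropanoic acid
Product: 12 tert-butyl (2S)-3-(2,2-dimethyl-1,3-benzodioxol-5-yl)-2-hydroxypropanoate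
Conditions: tert-butyl 2,2,2-trichloroacetimidate, CH2Cl2/cyclohexane, rt
Reagents that add atoms: tert-butyl 2,2,2-trichloroacetimidate, CC(C)(C)OC(=N)C(Cl)(Cl)Cl
Why: The carboxylic acid itself protonates the imidate and is tert-butylated, whereas the secondary alcohol needs a Lewis acid to react, so esterification is chemoselective and leaves the stereocentre alone.

Step 8
Reactants: 12 tert-butyl (2S)-3-(2,2-dimethyl-1,3-benzodioxol-5-yl)-2-hydroxypropanoate (2.1 equiv), 13 itaconic acid (2-methylidenebutanedioic acid)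
Product: 14 bis[(2R)-1-tert-butoxy-3-(2,2-dimethyl-1,3-benzodioxol-5-yl)-1-oxopropan-2-yl] 2-methylidenebutanedioate
Conditions: PPh3, DIAD, THF, 0 °C → rt
Reagents that add atoms: none
Why: Double Mitsunobu esterification, in which each itaconate carboxylate displaces the alkoxyphosphonium of the α-hydroxy ester by SN2 with inversion (S → R at both lactate carbons); the carboxyl groups are never activated, so neither anhydride formation nor isomerisation to citraconate or mesaconate is expected.

Step 9
Reactants: 7 tert-butyl (R)-(6-iodo-2,2-dimethyl-1,3-benzodioxol-5-yl)(2,2-dimethyl-1,3-benzodioxol-5-yl)methyl carbonate (1.1 equiv), 14 bis[(2R)-1-tert-butoxy-3-(2,2-dimethyl-1,3-benzodioxol-5-yl)-1-oxopropan-2-yl] 2-methylidenebutanedioate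
Product: 16 protected rabdosiin (tetra-acetonide bis-tert-butyl ester; full name in the compound list), via arylidenesuccinate 15 (not isolated)
Conditions: Pd(OAc)2 (5 mol %), DPEphos (6 mol %), K2CO3 (2 equiv), n-Bu4NBr (20 mol %), 1,4-dioxane, 70 °C then 95 °C, argon
Reagents that add atoms: none
Why: Proposed new method: zerovalent palladium first inserts into the C4a–I bond of 7, adds to the unsubstituted CH2 terminus (C4) of itaconate 14 and undergoes syn β-hydride elimination to the (E)-arylidenesuccinate 15 (Mizoroki–Heck; the new C4–C4a bond), the E geometry holding the CH2CO2R arm (C2) cis to ring A. At the higher temperature the same catalyst ionises the doubly benzylic C1–OBoc bond with inversion to a cationic η3-benzylpalladium, CO2 is lost, and the tert-butoxide set free deprotonates C2–H (α to an ester and vinylogous through C3=C4 to ring A) to a soft dienolate, whose α-carbon attacks C1 on the face away from palladium and closes ring B in a 6-(enolexo)-exo-tet mode (the γ-carbon C4 could only give a four-membered ring). The closest known reactions are the Heck arylation of itaconates to arylidenesuccinates and the palladium-catalysed, net-retentive benzylic (Tsuji–Trost-type) alkylation of diarylmethyl carbonates by stabilised carbanions; new are their union in one domino and an ester dienolate as the nucleophile. C1 is controlled by the substrate: two inversions give net retention, so (R)-7 should give (1R). C2 is under thermodynamic control, being epimerisable through the same dienolate and settling trans to the C1 aryl group (2S), the arrangement of the natural 1-aryl-1,2-dihydronaphthalene lignans. The step needs chemoselectivity (C–I before C–O, secured by the iodide and the temperature ramp), terminal regioselectivity in the Heck event (secured by the 1,1-disubstituted acrylate) and fidelity at C1 (secured by the low-polarity solvent, which suppresses uncatalysed ionisation, and by fast intramolecular capture).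

Step 10
Reactants: 16 protected rabdosiin (tetra-acetonide bis-tert-butyl ester)
Product: 17 rabdosiin
Conditions: TFA/H2O (9:1), argon, 0 °C → rt
Reagents that add atoms: none
Why: Acidolysis should remove the four catechol acetonides (hydrolysis to acetone) and the two tert-butyl esters (loss of isobutene) in one operation, while the depside esters, the C3=C4 enoate and all four stereocentres are untouched by non-oxidising acid.

**Compound list**

1 | 5-bromo-2,2-dimethyl-1,3-benzodioxole | CC1(C)Oc2ccc(Br)cc2O1 | starting material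
2 | 2,2-dimethyl-1,3-benzodioxole-5-carbaldehyde | O=Cc1ccc2OC(C)(C)Oc2c1 | intermediate
3 | 6-iodo-2,2-dimethyl-1,3-benzodioxole-5-carbaldehyde | O=Cc1cc2OC(C)(C)Oc2cc1I | intermediate
4 | (2,2-dimethyl-1,3-benzodioxol-5-yl)lithium | [Li]c1ccc2OC(C)(C)Oc2c1 | intermediate
5 | butyl(2,2-dimethyl-1,3-benzodioxol-5-yl)zinc | CCCC[Zn]c1ccc2OC(C)(C)Oc2c1 | intermediate
6 | (R)-(6-iodo-2,2-dimethyl-1,3-benzodioxol-5-yl)(2,2-dimethyl-1,3-benzodioxol-5-yl)methanol | O[C@@H](c1cc2OC(C)(C)Oc2cc1I)c1ccc2OC(C)(C)Oc2c1 | intermediate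
7 | tert-butyl (R)-(6-iodo-2,2-dimethyl-1,3-benzodioxol-5-yl)(2,2-dimethyl-1,3-benzodioxol-5-yl)methyl carbonate | CC(C)(C)OC(=O)O[C@@H](c1cc2OC(C)(C)Oc2cc1I)c1ccc2OC(C)(C)Oc2c1 | intermediate
8 | methyl (S)-oxirane-2-carboxylate | COC(=O)[C@@H]1CO1 | starting material
9 | (2,2-dimethyl-1,3-benzodioxol-5-yl)magnesium bromide | Br[Mg]c1ccc2OC(C)(C)Oc2c1 | intermediate
10 | methyl (2S)-3-(2,2-dimethyl-1,3-benzodioxol-5-yl)-2-hydroxypropanoate | COC(=O)[C@@H](O)Cc1ccc2OC(C)(C)Oc2c1 | intermediate
11 | (2S)-3-(2,2-dimethyl-1,3-benzodioxol-5-yl)-2-hydroxypropanoic acid | OC(=O)[C@@H](O)Cc1ccc2OC(C)(C)Oc2c1 | intermediate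
12 | tert-butyl (2S)-3-(2,2-dimethyl-1,3-benzodioxol-5-yl)-2-hydroxypropanoate | CC(C)(C)OC(=O)[C@@H](O)Cc1ccc2OC(C)(C)Oc2c1 | intermediate
13 | itaconic acid (2-methylidenebutanedioic acid) | C=C(CC(=O)O)C(=O)O | starting material
14 | bis[(2R)-1-tert-butoxy-3-(2,2-dimethyl-1,3-benzodioxol-5-yl)-1-oxopropan-2-yl] 2-methylidenebutanedioate | C=C(CC(=O)O[C@H](Cc1ccc2OC(C)(C)Oc2c1)C(=O)OC(C)(C)C)C(=O)O[C@H](Cc1ccc2OC(C)(C)Oc2c1)C(=O)OC(C)(C)C | intermediate
15 | bis[(2R)-1-tert-butoxy-3-(2,2-dimethyl-1,3-benzodioxol-5-yl)-1-oxopropan-2-yl] (2E)-2-[(6-{(R)-[(tert-butoxycarbonyl)oxy](2,2-dimethyl-1,3-benzodioxol-5-yl)methyl}-2,2-dimethyl-1,3-benzodioxol-5-yl)methylidene]butanedioate | CC(C)(C)OC(=O)O[C@@H](c1cc2OC(C)(C)Oc2cc1/C=C(\CC(=O)O[C@H](Cc1ccc2OC(C)(C)Oc2c1)C(=O)OC(C)(C)C)C(=O)O[C@H](Cc1ccc2OC(C)(C)Oc2c1)C(=O)OC(C)(C)C)c1ccc2OC(C)(C)Oc2c1 | intermediate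
16 | protected rabdosiin: bis[(2R)-1-tert-butoxy-3-(2,2-dimethyl-1,3-benzodioxol-5-yl)-1-oxopropan-2-yl] (5R,6S)-5-(2,2-dimethyl-1,3-benzodioxol-5-yl)-2,2-dimethyl-5,6-dihydronaphtho[2,3-d][1,3]dioxole-6,7-dicarboxylate (C5 and C6 are C1 and C2 of ring B) | O=C(O[C@H](Cc1ccc2OC(C)(C)Oc2c1)C(=O)OC(C)(C)C)C1=Cc2cc3OC(C)(C)Oc3cc2[C@@H](c2ccc3OC(C)(C)Oc3c2)[C@@H]1C(=O)O[C@H](Cc1ccc2OC(C)(C)Oc2c1)C(=O)OC(C)(C)C | intermediate
17 | rabdosiin, (1R,2S) in ring B, both depside carbons R | O=C(O[C@H](Cc1ccc(O)c(O)c1)C(=O)O)C1=Cc2cc(O)c(O)cc2[C@@H](c2ccc(O)c(O)c2)[C@@H]1C(=O)O[C@H](Cc1ccc(O)c(O)c1)C(=O)O | target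

**Step count**

Total: 10 steps. Longest linear sequence: 6 steps (1 → 2 → 3 → 6 → 7 → 16 → 17; the branch 1 + 8 → 10 → 11 → 12 → 14 → 16 → 17 is equally long).

**Steps most likely to fail**

1. Step 9 (proposed new method). Several processes may go wrong:
   - The two palladium events may lose their order: ionisation at C1 before the Heck event would allow the itaconate dienolate to be benzylated between molecules at its γ-carbon.
   - Configuration at C1 may erode through uncatalysed ionisation, or invert if the dienolate is delivered through the metal (the enantiomeric carbonate would then be needed).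
   - The lactate centres may epimerise under base.
   - The arylpalladium may attack ring C directly to give a fluorene.

   The fallback uses known chemistry, sets out from 2 and 12 and comes back at 16. A double Stobbe condensation of 2 (2.2 equiv) with dimethyl succinate (NaOMe, MeOH, reflux; then aq. NaOH) gives (2E,3E)-2,3-bis[(2,2-dimethyl-1,3-benzodioxol-5-yl)methylidene]butanedioic acid F1. Methylation (MeI, K2CO3, DMF) gives its dimethyl ester F2. TfOH in CH2Cl2 at 0 °C protonates one arylidene unit, and the benzylic cation is captured by the other aryl ring para to its oxygen (Friedel–Crafts closure of ring B, here through C1–C8a), giving racemic trans-dimethyl 5-aryl-5,6-dihydronaphthodioxole-6,7-dicarboxylate F3. LiOH hydrolysis gives the racemic trans diacid F4. A double Mitsunobu esterification of F4 with 12 (PPh3, DIAD, THF) gives 16 together with its (1S,2R) diastereomer F5. The two are separated by chromatography, the (R)-lactate arms serving as the resolving element.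

2. Step 3. Facial selectivity may be poor (or its sense reversed) on the electron-rich ortho-iodo aldehyde, and butyl may transfer in competition with aryl. A reversed sense alone is corrected with the antipodal ligand. The fallback sets out from 3 and 1 and comes back at 6. The Grignard reagent 9 made from 1 adds to 3 (THF, −78 °C) to give the racemic benzhydrol F6. MnO2 in CH2Cl2 oxidises it to (6-iodo-2,2-dimethyl-1,3-benzodioxol-5-yl)(2,2-dimethyl-1,3-benzodioxol-5-yl)methanone F7. A Corey–Bakshi–Shibata reduction (BH3·SMe2, 2-methyl-CBS-oxazaborolidine, THF, −20 °C), in which the twisted ortho-iodoaryl ring should act as the large group, then returns (R)-6; the oxazaborolidine is used as whichever enantiomer delivers this configuration.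

3. Step 8. The activated β-aryl lactate may eliminate to the cinnamate under Mitsunobu activation, the second esterification may stall, or the phosphine may add to the itaconate in conjugate fashion. The fallback sets out from 12 and 13 and comes back at 14. Alcohol 12 is converted with Tf2O and 2,6-lutidine (CH2Cl2, −78 °C) into tert-butyl (2S)-3-(2,2-dimethyl-1,3-benzodioxol-5-yl)-2-(trifluoromethylsulfonyloxy)propanoate F8. This isolated electrophile is displaced with inversion by dicesium itaconate (13, Cs2CO3, DMF, 0 °C), a carboxylate SN2 alkylation that needs no phosphine and gives 14 directly.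

Further compounds

F1 | step 9 | (2E,3E)-2,3-bis[(2,2-dimethyl-1,3-benzodioxol-5-yl)methylidene]butanedioic acid | OC(=O)/C(=C/c1ccc2OC(C)(C)Oc2c1)C(=C/c1ccc2OC(C)(C)Oc2c1)\C(=O)O
F2 | step 9 | dimethyl (2E,3E)-2,3-bis[(2,2-dimethyl-1,3-benzodioxol-5-yl)methylidene]butanedioate | COC(=O)/C(=C/c1ccc2OC(C)(C)Oc2c1)C(=C/c1ccc2OC(C)(C)Oc2c1)\C(=O)OC
F3 | step 9 | rac-dimethyl (5R,6S)-5-(2,2-dimethyl-1,3-benzodioxol-5-yl)-2,2-dimethyl-5,6-dihydronaphtho[2,3-d][1,3]dioxole-6,7-dicarboxylate (racemate, trans; one enantiomer drawn) | COC(=O)C1=Cc2cc3OC(C)(C)Oc3cc2[C@@H](c2ccc3OC(C)(C)Oc3c2)[C@@H]1C(=O)OC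
F4 | step 9 | rac-(5R,6S)-5-(2,2-dimethyl-1,3-benzodioxol-5-yl)-2,2-dimethyl-5,6-dihydronaphtho[2,3-d][1,3]dioxole-6,7-dicarboxylic acid (racemate, trans; one enantiomer drawn) | OC(=O)C1=Cc2cc3OC(C)(C)Oc3cc2[C@@H](c2ccc3OC(C)(C)Oc3c2)[C@@H]1C(=O)O
F5 | step 9 | (5S,6R) diastereomer of 16, bis[(2R)-1-tert-butoxy-3-(2,2-dimethyl-1,3-benzodioxol-5-yl)-1-oxopropan-2-yl] (5S,6R)-5-(2,2-dimethyl-1,3-benzodioxol-5-yl)-2,2-dimethyl-5,6-dihydronaphtho[2,3-d][1,3]dioxole-6,7-dicarboxylate | O=C(O[C@H](Cc1ccc2OC(C)(C)Oc2c1)C(=O)OC(C)(C)C)C1=Cc2cc3OC(C)(C)Oc3cc2[C@H](c2ccc3OC(C)(C)Oc3c2)[C@H]1C(=O)O[C@H](Cc1ccc2OC(C)(C)Oc2c1)C(=O)OC(C)(C)C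
F6 | step 3 | rac-(6-iodo-2,2-dimethyl-1,3-benzodioxol-5-yl)(2,2-dimethyl-1,3-benzodioxol-5-yl)methanol | OC(c1cc2OC(C)(C)Oc2cc1I)c1ccc2OC(C)(C)Oc2c1
F7 | step 3 | (6-iodo-2,2-dimethyl-1,3-benzodioxol-5-yl)(2,2-dimethyl-1,3-benzodioxol-5-yl)methanone | O=C(c1cc2OC(C)(C)Oc2cc1I)c1ccc2OC(C)(C)Oc2c1
F8 | step 8 | tert-butyl (2S)-3-(2,2-dimethyl-1,3-benzodioxol-5-yl)-2-(trifluoromethylsulfonyloxy)propanoate | CC(C)(C)OC(=O)[C@@H](OS(=O)(=O)C(F)(F)F)Cc1ccc2OC(C)(C)Oc2c1
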